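## Retrosynthetic overview

Target numbering (spiro[5.5]undecane): C1(=O)–C2(Me)=C3(OMe)–C4Me2–C5(=O)–C6(spiro); C7(iPr)–C8–C9=C10(4‑methylpent‑3‑enyl)–C11.

1. The cyclohexene ring (C6–C11) is opened at C9=C10 by ring-closing metathesis; the terminal alkene at C8–C9 comes from a CH2CH2OH arm by oxidation and methylenation.
2. In the dione ring, C1(=O)–C2(Me)=C3(OMe)–C4Me2 is the full carbon and oxygen pattern of 3‑methoxy‑2,4,4‑trimethylcyclobut‑2‑enone, and C5(=O)–C6 is the carbonyl/α‑carbon pair of a δ‑lactone whose ring oxygen becomes that CH2CH2OH arm.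
3. In the key step the lactone enolate adds to the cyclobutenone C=O, the cyclobutenolate opens (4π), and the CMe2 terminus of the dienolate is acylated by the lactone carbonyl. C5–C6 is thereby inserted between C1 and C4, so the four-membered ring becomes the six-membered ring and quaternary C6 is created. The enabling feature is the 1,3‑diketone at quaternary C6, flanked by a vinylogous ester (C1–C3) on one side and a quaternary CMe2 (C4) on the other.
4. C7 is set by Rh-catalysed asymmetric 1,4‑addition to 5,6‑dihydropyran‑2‑one. C6 is set by attack anti to the isopropyl group on the lactone enolate; with the lactone, not the later cyclohexene, as template, this places the C1 carbonyl cis to isopropyl, as the target requires.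
5. Ring order: cyclobutenone ([2+2]) → dione ring by two-atom ring expansion (the lactone ring is opened) → cyclohexene by RCM.

Key step: step 9

Remark: 1‑ethoxyprop‑1‑yne (13) and the isopropenyl pinacol boronate (7) are taken as commercial, and (R)‑BINAP is taken, by analogy with Rh-catalysed additions to cyclic enones, as the antipode that gives the 4R lactone (otherwise the other antipode is used).

## Route

Step 1
Reactants: 1 5‑bromo‑2‑methylpent‑2‑ene; 2 prop‑2‑yn‑1‑ol
Product: 4 6‑methyl‑2‑methylidenehept‑5‑en‑1‑ol, via Grignard reagent 3 (not isolated)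
Conditions: Mg, THF, rt; then 2 (0.45 equiv), CuI (10 mol %), Et2O–THF, 0 °C to reflux; aq. NH4Cl
Reagents that add atoms: none
Why: Copper-catalysed anti-carbomagnesiation of the magnesium alkoxide of propargyl alcohol (Duboudin type) delivers the alkyl group to the internal alkyne carbon through a five-membered oxamagnesacycle, so protonolysis should give the 2‑substituted allylic alcohol, and no stereocenter arises.

Step 2
Reactants: 4 6‑methyl‑2‑methylidenehept‑5‑en‑1‑ol
Product: 5 2‑(bromomethyl)‑6‑methylhepta‑1,5‑diene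
Conditions: CBr4, PPh3, CH2Cl2, 0 °C
Reagents that add atoms: carbon tetrabromide, BrC(Br)(Br)Br
Why: Appel bromination of a primary allylic alcohol runs under neutral conditions that spare the trisubstituted alkene, and SN2 and SN2' displacement lead to the same bromide.

Step 3
Reactants: 6 5,6‑dihydro‑2H‑pyran‑2‑one; 7 4,4,5,5‑tetramethyl‑2‑(prop‑1‑en‑2‑yl)‑1,3,2‑dioxaborolane
Product: 8 (4R)‑4‑(prop‑1‑en‑2‑yl)oxan‑2‑one
Conditions: [Rh(cod)OH]2 (cat.), (R)‑BINAP (cat.), dioxane–H2O (10:1), 50 °C
Reagents that add atoms: none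
Why: Hayashi–Miyaura Rh(I)/BINAP-catalysed 1,4‑addition of an alkenylboron reagent to an α,β‑unsaturated δ‑lactone, in which the chiral Rh–BINAP alkenyl complex selects the face of the C3=C4 bond and thereby sets C4.

Step 4
Reactants: 8 (4R)‑4‑(prop‑1‑en‑2‑yl)oxan‑2‑one
Product: 9 (4R)‑4‑(propan‑2‑yl)oxan‑2‑one
Conditions: H2 (1 atm), RhCl(PPh3)3 (cat.), PhH–EtOH, rt
Reagents that add atoms: none
Why: Homogeneous hydrogenation with Wilkinson's catalyst saturates the only (1,1‑disubstituted) alkene without the double-bond migration that could erase the allylic C4 stereocenter.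

Step 5
Reactants: 9 (4R)‑4‑(propan‑2‑yl)oxan‑2‑one; 5 2‑(bromomethyl)‑6‑methylhepta‑1,5‑diene
Product: 11 (3S,4S)‑3‑(6‑methyl‑2‑methylidenehept‑5‑en‑1‑yl)‑4‑(propan‑2‑yl)oxan‑2‑one, via lithium enolate 10 (not isolated)
Conditions: LDA, THF, −78 °C; then 5, DMPU, −78 to −30 °C
Reagents that add atoms: none
Why: Alkylation of the lithium lactone enolate with a reactive allylic bromide should occur anti to the C4 isopropyl group (trans product), although the C3 configuration is of no consequence because this centre is enolised again in step 9.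

Step 6
Reactants: 12 2‑methylpropanoyl chloride; 13 1‑ethoxyprop‑1‑yne
Product: 15 3‑ethoxy‑2,4,4‑trimethylcyclobut‑2‑en‑1‑one, via dimethylketene 14 (not isolated)
Conditions: Et3N, MeCN, 60 °C (slow addition of 12)
Reagents that add atoms: none
Why: Thermal [2+2] cycloaddition of a ketene generated in situ by dehydrochlorination with an electron-rich ynol ether, the nucleophilic methyl-bearing alkyne carbon bonding to the ketene carbonyl carbon to give the 3‑alkoxycyclobutenone regiochemistry.

Step 7
Reactants: 15 3‑ethoxy‑2,4,4‑trimethylcyclobut‑2‑en‑1‑one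
Product: 16 3‑hydroxy‑2,4,4‑trimethylcyclobut‑2‑en‑1‑one
Conditions: 1 M HCl, THF, rt
Reagents that add atoms: water, O
Why: Acid hydrolysis of the vinylogous ester by addition of water at C3 and loss of ethanol should give the stable enol of 2,2,4‑trimethylcyclobutane‑1,3‑dione.

Step 8
Reactants: 16 3‑hydroxy‑2,4,4‑trimethylcyclobut‑2‑en‑1‑one
Product: 17 3‑methoxy‑2,4,4‑trimethylcyclobut‑2‑en‑1‑one
Conditions: TMSCHN2, PhMe–MeOH, 0 °C
Reagents that add atoms: (trimethylsilyl)diazomethane, C[Si](C)(C)C=[N+]=[N-]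
Why: O‑Methylation of the strongly acidic vinylogous acid with the diazomethane surrogate is regiochemically unambiguous because the two enol oxygens of this ring are symmetry-equivalent.

Step 9
Reactants: 11 (3S,4S)‑3‑(6‑methyl‑2‑methylidenehept‑5‑en‑1‑yl)‑4‑(propan‑2‑yl)oxan‑2‑one; 17 3‑methoxy‑2,4,4‑trimethylcyclobut‑2‑en‑1‑one
Product: 21 (2R)‑2‑[(3S)‑1‑hydroxy‑4‑methylpentan‑3‑yl]‑5‑methoxy‑4,6,6‑trimethyl‑2‑(6‑methyl‑2‑methylidenehept‑5‑en‑1‑yl)cyclohex‑4‑ene‑1,3‑dione, via lithium enolate 18 (not isolated), via lithium cyclobutenolate 19 (not isolated), via lithium dienolate 20 (not isolated)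
Conditions: LDA (1.05 equiv), THF, −78 °C; then 17, −78 °C to 0 °C; AcOH, −78 °C
Reagents that add atoms: none
Why: Proposed new method: enolate 18 adds 1,2 to the strained C1=O of 17 (C3 is a fully substituted vinylogous-ester carbon, so conjugate addition is disfavoured) to give alkoxide 19, which undergoes oxy-anion-accelerated conrotatory 4π ring opening with O– rotating outward and the lactone-bearing carbon inward, so that (Z)-dienolate 20 holds its CMe2 terminus next to the lactone carbonyl. That terminus then attacks the lactone C=O (6‑(enolendo)‑exo‑trig closure; α‑attack or O‑acylation would need a four-membered ring), the lactone alkoxide leaves, and the net result is insertion of the lactone C(=O)–Cα unit between C1 and C4 of the four-membered ring. The closest known reaction types are the alkoxide-accelerated electrocyclic opening of cyclobutenolates made by 1,2‑addition of organolithiums to cyclobutenones and squarates, the thermal cyclobutenone-to-vinylketene ring expansions, and the Dieckmann condensation. The only ring closed is the six-membered dione ring, by the vinylogous Dieckmann step just named, at the expense of the lactone ring. The quaternary centre is set in the first C–C bond formation, the cyclobutenone approaching the half-chair lactone enolate anti to the pseudo-axial C4 isopropyl group, and the existing C4 centre is untouched. The step needs this anti facial selectivity, which the lactone template secures, and kinetic control of the last acyl transfer, which a cold acetic acid quench should secure before the liberated alkoxide can re-add to the non-enolisable 1,3‑diketone.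

Step 10
Reactants: 21 (2R)‑2‑[(3S)‑1‑hydroxy‑4‑methylpentan‑3‑yl]‑5‑methoxy‑4,6,6‑trimethyl‑2‑(6‑methyl‑2‑methylidenehept‑5‑en‑1‑yl)cyclohex‑4‑ene‑1,3‑dione
Product: 22 (3S)‑3‑[(1R)‑4‑methoxy‑3,5,5‑trimethyl‑1‑(6‑methyl‑2‑methylidenehept‑5‑en‑1‑yl)‑2,6‑dioxocyclohex‑3‑en‑1‑yl]‑4‑methylpentanal
Conditions: Dess–Martin periodinane, CH2Cl2, rt
Reagents that add atoms: none
Why: Dess–Martin oxidation converts the primary alcohol into the aldehyde under neutral conditions, avoiding alkoxide formation next to the non-enolisable 1,3‑diketone.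

Step 11
Reactants: 22 (3S)‑3‑[(1R)‑4‑methoxy‑3,5,5‑trimethyl‑1‑(6‑methyl‑2‑methylidenehept‑5‑en‑1‑yl)‑2,6‑dioxocyclohex‑3‑en‑1‑yl]‑4‑methylpentanal
Product: 23 (2R)‑5‑methoxy‑4,6,6‑trimethyl‑2‑[(3S)‑2‑methylhex‑5‑en‑3‑yl]‑2‑(6‑methyl‑2‑methylidenehept‑5‑en‑1‑yl)cyclohex‑4‑ene‑1,3‑dione
Conditions: Ph3PCH3Br, KHMDS, THF, −78 to 0 °C
Reagents that add atoms: methyltriphenylphosphonium bromide, C[P+](c1ccccc1)(c1ccccc1)c1ccccc1.[Br-]
Why: Wittig methylenation should be selective for the aldehyde because both ring ketones are flanked by fully substituted carbons and one is also a vinylogous ester.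

Step 12
Reactants: 23 (2R)‑5‑methoxy‑4,6,6‑trimethyl‑2‑[(3S)‑2‑methylhex‑5‑en‑3‑yl]‑2‑(6‑methyl‑2‑methylidenehept‑5‑en‑1‑yl)cyclohex‑4‑ene‑1,3‑dione
Product: 24 (6R,7S)‑3‑methoxy‑2,4,4‑trimethyl‑10‑(4‑methylpent‑3‑en‑1‑yl)‑7‑(propan‑2‑yl)spiro[5.5]undeca‑2,9‑diene‑1,5‑dione (target, CNP0419264.1)
Conditions: Grubbs II (5 mol %), CH2Cl2, 40 °C
Reagents that add atoms: none
Why: Ring-closing metathesis with a second-generation Ru carbene joins the monosubstituted and the 1,1‑disubstituted alkene to the six-membered ring with a trisubstituted double bond, the prenyl-type alkene staying inert (it could only close a nine-membered ring), and no stereocenter is affected.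

## Compound list

1 | 5‑bromo‑2‑methylpent‑2‑ene | CC(C)=CCCBr | starting material
2 | prop‑2‑yn‑1‑ol | C#CCO | starting material
3 | (4‑methylpent‑3‑en‑1‑yl)magnesium bromide | CC(C)=CCC[Mg]Br | intermediate
4 | 6‑methyl‑2‑methylidenehept‑5‑en‑1‑ol | C=C(CO)CCC=C(C)C | intermediate
5 | 2‑(bromomethyl)‑6‑methylhepta‑1,5‑diene | C=C(CBr)CCC=C(C)C | intermediate
6 | 5,6‑dihydro‑2H‑pyran‑2‑one | O=C1C=CCCO1 | starting material
7 | 4,4,5,5‑tetramethyl‑2‑(prop‑1‑en‑2‑yl)‑1,3,2‑dioxaborolane | CC(=C)B1OC(C)(C)C(C)(C)O1 | starting material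
8 | (4R)‑4‑(prop‑1‑en‑2‑yl)oxan‑2‑one | O=C1OCC[C@H](C1)C(C)=C | intermediate
9 | (4R)‑4‑(propan‑2‑yl)oxan‑2‑one | O=C1OCC[C@H](C1)C(C)C | intermediate
10 | lithium enolate of 9 (C4 configuration unchanged) | [Li]OC1=C[C@@H](CCO1)C(C)C | intermediate
11 | (3S,4S)‑3‑(6‑methyl‑2‑methylidenehept‑5‑en‑1‑yl)‑4‑(propan‑2‑yl)oxan‑2‑one (trans) | O=C1OCC[C@H]([C@@H]1CC(=C)CCC=C(C)C)C(C)C | intermediate
12 | 2‑methylpropanoyl chloride | CC(C)C(Cl)=O | starting material
13 | 1‑ethoxyprop‑1‑yne | CC#COCC | starting material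
14 | dimethylketene | CC(C)=C=O | intermediate
15 | 3‑ethoxy‑2,4,4‑trimethylcyclobut‑2‑en‑1‑one | CCOC1=C(C)C(=O)C1(C)C | intermediate
16 | 3‑hydroxy‑2,4,4‑trimethylcyclobut‑2‑en‑1‑one | OC1=C(C)C(=O)C1(C)C | intermediate
17 | 3‑methoxy‑2,4,4‑trimethylcyclobut‑2‑en‑1‑one | COC1=C(C)C(=O)C1(C)C | intermediate
18 | lithium enolate of 11 (C4 configuration unchanged) | [Li]OC1=C(CC(=C)CCC=C(C)C)[C@@H](CCO1)C(C)C | intermediate
19 | lithium 1‑[(3R,4S)‑lactonyl]‑3‑methoxy‑2,4,4‑trimethylcyclobut‑2‑en‑1‑olate, the 1,2‑adduct of 18 and 17 (carbinol centre undefined, lost in the next event) | [Li]OC1(C(C)=C(OC)C1(C)C)[C@]2(CC(=C)CCC=C(C)C)C(=O)OCC[C@H]2C(C)C | intermediate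
20 | ring-opened lithium (Z)‑dienolate, lactone carbon cis to the C(OMe)=CMe2 unit | [Li]O/C([C@]1(CC(=C)CCC=C(C)C)C(=O)OCC[C@H]1C(C)C)=C(\C)C(OC)=C(C)C | intermediate
21 | (2R)‑2‑[(3S)‑1‑hydroxy‑4‑methylpentan‑3‑yl]‑5‑methoxy‑4,6,6‑trimethyl‑2‑(6‑methyl‑2‑methylidenehept‑5‑en‑1‑yl)cyclohex‑4‑ene‑1,3‑dione | COC1=C(C)C(=O)[C@@](CC(=C)CCC=C(C)C)([C@@H](CCO)C(C)C)C(=O)C1(C)C | intermediate
22 | (3S)‑3‑[(1R)‑4‑methoxy‑3,5,5‑trimethyl‑1‑(6‑methyl‑2‑methylidenehept‑5‑en‑1‑yl)‑2,6‑dioxocyclohex‑3‑en‑1‑yl]‑4‑methylpentanal | COC1=C(C)C(=O)[C@@](CC(=C)CCC=C(C)C)([C@@H](CC=O)C(C)C)C(=O)C1(C)C | intermediate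
23 | (2R)‑5‑methoxy‑4,6,6‑trimethyl‑2‑[(3S)‑2‑methylhex‑5‑en‑3‑yl]‑2‑(6‑methyl‑2‑methylidenehept‑5‑en‑1‑yl)cyclohex‑4‑ene‑1,3‑dione | COC1=C(C)C(=O)[C@@](CC(=C)CCC=C(C)C)([C@@H](CC=C)C(C)C)C(=O)C1(C)C | intermediate
24 | (6R,7S)‑3‑methoxy‑2,4,4‑trimethyl‑10‑(4‑methylpent‑3‑en‑1‑yl)‑7‑(propan‑2‑yl)spiro[5.5]undeca‑2,9‑diene‑1,5‑dione | COC1=C(C)C(=O)[C@]2(CC(CCC=C(C)C)=CC[C@H]2C(C)C)C(=O)C1(C)C | target

## Step count and risks

Total step count: 12. Longest linear sequence: 7 steps (for example steps 6, 7, 8, 9, 10, 11, 12).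

Steps most likely to fail:

1. Step 9 (Proposed new method). The aldol addition of the fully substituted enolate to the hindered ring carbonyl may revert faster than the four-membered ring opens. Conjugate addition–elimination at C3 may also compete, and the liberated alkoxide may re-add to the non-enolisable diketone and cleave it. The fallback is stepwise and uses known reactions; it sets out from 17 and 11. Thermolysis of 17 in toluene in the presence of pentafluorophenol should trap the vinylketene as pentafluorophenyl 3‑methoxy‑2,4‑dimethylpent‑3‑enoate F1. C‑Acylation of the lithium enolate of 11 with this active ester, again anti to the isopropyl group, should give the β‑keto lactone (3R,4S)‑3‑(3‑methoxy‑2,4‑dimethylpent‑3‑enoyl)‑3‑(6‑methyl‑2‑methylidenehept‑5‑en‑1‑yl)‑4‑(propan‑2‑yl)oxan‑2‑one F2. KHMDS then removes the doubly activated C–H between ketone and enol ether, and the dienolate closes by Dieckmann-type attack on the lactone carbonyl, coming back to the route at 21.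

2. Step 7. Water may attack a ring carbonyl of the strained dione and open the four-membered ring during the enol-ether hydrolysis, and the small, acidic, water-soluble product may be lost on isolation. The fallback sets out from 12. Dimethylketene 14, generated as in step 6, is combined in a [2+2] cycloaddition with 1,1‑dimethoxyprop‑1‑ene F3 (from trimethyl orthopropionate by elimination of methanol) to give 3,3‑dimethoxy‑2,4,4‑trimethylcyclobutan‑1‑one F4. This should lose methanol on warming with catalytic TsOH and come back to the route at 17, bypassing steps 7 and 8.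

3. Step 1. The carbomagnesiation may stall or lose regiocontrol, and part of the Grignard reagent is consumed by Wurtz coupling and protonation. The fallback sets out from 9 and 1. Alkylation of the lithium enolate of 9 with 2,3‑dibromopropene should give (3S,4S)‑3‑(2‑bromoprop‑2‑en‑1‑yl)‑4‑(propan‑2‑yl)oxan‑2‑one F5. Negishi coupling with (4‑methylpent‑3‑en‑1‑yl)zinc bromide F6 (from 1 and activated zinc; Pd(dppf)Cl2, THF) then comes back to the route at 11, bypassing steps 1, 2 and 5.

## Further compounds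

F1 | step 9 | pentafluorophenyl 3‑methoxy‑2,4‑dimethylpent‑3‑enoate (racemic at C2) | CC(C(=O)Oc1c(F)c(F)c(F)c(F)c1F)C(OC)=C(C)C
F2 | step 9 | (3R,4S)‑3‑(3‑methoxy‑2,4‑dimethylpent‑3‑enoyl)‑3‑(6‑methyl‑2‑methylidenehept‑5‑en‑1‑yl)‑4‑(propan‑2‑yl)oxan‑2‑one (side-chain C2 as a mixture) | CC(C(=O)[C@]1(CC(=C)CCC=C(C)C)C(=O)OCC[C@H]1C(C)C)C(OC)=C(C)C
F3 | step 7 | 1,1‑dimethoxyprop‑1‑ene | CC=C(OC)OC
F4 | step 7 | 3,3‑dimethoxy‑2,4,4‑trimethylcyclobutan‑1‑one (racemic) | COC1(OC)C(C)C(=O)C1(C)C
F5 | step 1 | (3S,4S)‑3‑(2‑bromoprop‑2‑en‑1‑yl)‑4‑(propan‑2‑yl)oxan‑2‑one | O=C1OCC[C@H]([C@@H]1CC(Br)=C)C(C)C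
F6 | step 1 | (4‑methylpent‑3‑en‑1‑yl)zinc bromide | CC(C)=CCC[Zn]Br
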